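Ring B of ferocaulidin (C5–C10) carries C6=O, the C7=C8 alkene with its C12 methyl, the C10 methyl and a functionalised C9. This is the atom pattern of 2,6-dimethyl-1,4-benzoquinone once its C5=C10 double bond has acted as a dienophile. The route therefore disconnects ring A at C1–C10 and C4–C5 and forms both bonds, ring A, the quaternary C10 stereocentre and the gem-dimethyl C4 in one catalytic enantioselective Diels–Alder reaction. The precursors are the purchased quinone and 4-methylpenta-1,3-diene. Later steps invert C5, hydrate C2=C3 to the axial 3-OH, turn C9=O into the CH–CH2–O–coumarin unit and restore the C6 enone.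

Key step: step 1

Remarks on the chemistry:
- Locants follow the drimane skeleton: ring A = C1–C5 and C10, ring B = C5–C10, C11 on C9, C12 on C8. C9 ketones are named as 11-nor compounds. "Drim" denotes the skeleton only; every configuration is given by its CIP descriptor.
- Assumption: the usual binding model (quinone C6=O on boron, the adjacent vinylic C–H against the ring oxygen, a C-aryl group behind the C5=C10 bond) assigns the required (10R) adduct to the catalyst from (S)-α,α-diphenylprolinol. If the sense proved opposite, the catalyst from (R)-α,α-diphenylprolinol would be used with no other change.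
- The catalyst is prepared from (S)-α,α-diphenylprolinol and tri(o-tolyl)boroxine (toluene, azeotropic removal of water) and activated with HNTf2 in CH2Cl2 just before use.

Step 1
Reactants: 1 2,6-dimethyl-1,4-benzoquinone; 2 4-methylpenta-1,3-diene
Product: 3 (5S,10R)-11-nordrima-2,7-diene-6,9-dione (cis-fused; H5 and the C10 methyl on the same face)
Conditions: (S)-B-(o-tolyl)diphenylprolinol-derived oxazaborolidinium triflimide (20 mol %), 2 (5 equiv), CH2Cl2, −78 → −20 °C
Reagents that add atoms: none
Why: Proposed new method: the triflimide-protonated oxazaborolidine binds the C6 carbonyl oxygen of 1 (the carbonyl flanked by two vinylic C–H, one of which contacts the catalyst oxygen) and polarises the C5=C10 bond so that the methyl-bearing C10 is the electrophilic end; the CH2 terminus of 2 bonds there first (C1–C10) while positive charge develops on the allylic gem-dimethyl terminus, which then closes on C5 (C4–C5) in a strongly asynchronous, suprafacial [4+2] cycloaddition. The closest known reaction type is the oxazaborolidinium-catalysed Diels–Alder reaction of alkyl-1,4-benzoquinones with 2-silyloxy- and alkyl-butadienes; new here is a diene whose Z-methyl disfavours the s-cis conformer, which the cationic Lewis acid should overcome by making the first bond formation Michael-like. Ring A, the only ring formed, closes as a six-membered carbocycle by the cycloaddition itself, both σ-bonds arriving on one face of the dienophile and giving the cis ring fusion. C10 is controlled by the catalyst, whose C-aryl group covers one face of the bound C5=C10 bond so that the diene adds to the other, and C5 is fixed relative to C10 by the suprafacial addition and is inverted in step 2. The step needs regioselectivity (CH2 to C10, CMe2 to C5) and π-facial selectivity: the first is secured by the polarisation of the bound enone and by the steric penalty of joining two fully substituted carbons, the second by the twofold symmetry of 1, which offers the catalyst only one kind of carbonyl lone pair and one kind of methyl-bearing double bond.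

Step 2
Reactants: 3 (5S,10R)-11-nordrima-2,7-diene-6,9-dione
Product: 4 (5R,10R)-11-nordrima-2,7-diene-6,9-dione (trans-fused; H5 anti to the C10 methyl)
Conditions: DBU (0.2 equiv), toluene, rt
Reagents that add atoms: none
Why: Base-mediated epimerisation of a cis quinone Diels–Alder adduct through the C5=C6 dienolate (C5–H is the only enolisable hydrogen because C10 is quaternary) should settle at the trans-fused decalin, so C5 is set under thermodynamic control with H5 anti to the C10 methyl.

Step 3
Reactants: 4 (5R,10R)-11-nordrima-2,7-diene-6,9-dione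
Product: 5 (5R,6S,10R)-6-hydroxy-11-nordrima-2,7-dien-9-one (6-OH syn to the C10 methyl)
Conditions: NaBH4 (1.0 equiv), CeCl3·7H2O, MeOH, −78 °C
Reagents that add atoms: none
Why: Luche 1,2-reduction should select the C6 carbonyl, flanked by two CH carbons, over the C9 carbonyl shielded by the quaternary C10 and the C8 methyl, and hydride should arrive anti to the axial C10 methyl to give the 6S alcohol, a configuration that is immaterial because C6 returns to a ketone in step 12.

Step 4
Reactants: 5 (5R,6S,10R)-6-hydroxy-11-nordrima-2,7-dien-9-one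
Product: 6 (5R,6S,10R)-6-(triethylsilyloxy)-11-nordrima-2,7-dien-9-one
Conditions: TESOTf, 2,6-lutidine, CH2Cl2, −78 → 0 °C
Reagents that add atoms: triethylsilyl trifluoromethanesulfonate, CC[Si](CC)(CC)OS(=O)(=O)C(F)(F)F
Why: Silylation of a hindered secondary alcohol with a silyl triflate and a non-nucleophilic base is standard protecting-group chemistry, and the small triethylsilyl ether masks C6 through the hydride, ylide and borane steps yet leaves with fluoride.

Step 5
Reactants: 6 (5R,6S,10R)-6-(triethylsilyloxy)-11-nordrima-2,7-dien-9-one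
Product: 7 (2S,3R,5R,6S,10R)-2,3-epoxy-6-(triethylsilyloxy)-11-nordrim-7-en-9-one (oxirane anti to the C10 methyl)
Conditions: mCPBA, NaHCO3, CH2Cl2, 0 °C
Reagents that add atoms: 3-chloroperoxybenzoic acid (mCPBA), OOC(=O)c1cccc(Cl)c1
Why: Prilezhaev epoxidation should take the isolated C2=C3 bond and spare the electron-poor enone C7=C8 bond, and the peracid should approach the face opposite the axial C10 methyl and the axial C4 methyl, which places the oxirane oxygen anti to the C10 methyl.

Step 6
Reactants: 7 (2S,3R,5R,6S,10R)-2,3-epoxy-6-(triethylsilyloxy)-11-nordrim-7-en-9-one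
Product: 9 (3S,5R,6S,9R,10R)-6-(triethylsilyloxy)-11-nordrim-7-ene-3,9-diol, via epoxy alcohol 8 (not isolated)
Conditions: LiAlH4 (excess), THF, 0 °C → reflux
Reagents that add atoms: none
Why: LiAlH4 first reduces the C9 enone carbonyl in 1,2-fashion (hydride anti to the C10 methyl, configuration immaterial) and then opens the oxirane by SN2 hydride attack at C2, the trans-diaxial (Fürst–Plattner) mode that also avoids the neopentyl C3, so the retained C3–O bond becomes the axial 3-OH anti to the C10 methyl (3S).

Step 7
Reactants: 9 (3S,5R,6S,9R,10R)-6-(triethylsilyloxy)-11-nordrim-7-ene-3,9-diol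
Product: 10 (3S,5R,6S,10R)-3-hydroxy-6-(triethylsilyloxy)-11-nordrim-7-en-9-one
Conditions: activated MnO2 (excess), CH2Cl2, rt
Reagents that add atoms: none
Why: MnO2 oxidises allylic alcohols selectively, so the C9 carbinol should return to the enone while the saturated C3–OH and the silyl ether stay untouched, and no stereocentre is formed.

Step 8
Reactants: 10 (3S,5R,6S,10R)-3-hydroxy-6-(triethylsilyloxy)-11-nordrim-7-en-9-one
Product: 11 (3S,5S,6S,10R)-6-(triethylsilyloxy)drima-7,9(11)-dien-3-ol
Conditions: Ph3PCH3Br (4 equiv), KOt-Bu (4 equiv), toluene, 90 °C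
Reagents that add atoms: methyltriphenylphosphonium bromide, C[P+](c1ccccc1)(c1ccccc1)c1ccccc1.[Br-]
Why: Wittig methylenation with excess ylide at elevated temperature is the standard answer to a hindered ketone that has no α-hydrogen, the free C3–OH merely consumes one equivalent of base, and H6 lies in the nodal plane of the enone so γ-deprotonation should not compete.

Step 9
Reactants: 11 (3S,5S,6S,10R)-6-(triethylsilyloxy)drima-7,9(11)-dien-3-ol
Product: 13 (3S,5S,6S,9R,10S)-6-(triethylsilyloxy)drim-7-ene-3,11-diol, via C11 alkylborane 12 (not isolated)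
Conditions: 9-BBN (3 equiv), THF, 0 → 50 °C; then NaOH, H2O2, 0 °C → rt
Reagents that add atoms: hydrogen peroxide, OO (oxygen of the C11–OH); 9-BBN, B1C2CCCC1CCC2 (its boron and bicycle stay only in 12, it gives hydrogen to C9)
Why: Hydroboration–oxidation with bulky 9-BBN should place boron on the terminal C11 in preference to the trisubstituted C7=C8 bond and deliver hydrogen to C9 on the face away from the pseudo-axial C10 methyl and the C6 silyloxy group, which sets C9 (9R) with C11 syn to the C10 methyl, and alkaline peroxide then converts C–B into C–OH.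

Step 10
Reactants: 13 (3S,5S,6S,9R,10S)-6-(triethylsilyloxy)drim-7-ene-3,11-diol; 14 umbelliferone
Product: 15 7-{[(3S,5S,6S,9R,10S)-3-hydroxy-6-(triethylsilyloxy)drim-7-en-11-yl]oxy}-2H-chromen-2-one
Conditions: 14 (1.5 equiv), PPh3, DIAD, THF, 0 °C → rt
Reagents that add atoms: none
Why: In this Mitsunobu etherification the acidic phenol (pKa about 8) is alkylated by the activated primary C11–OH, while the axial neopentyl C3–OH should be too hindered to react, and C11 is not a stereocentre.

Step 11
Reactants: 15 7-{[(3S,5S,6S,9R,10S)-3-hydroxy-6-(triethylsilyloxy)drim-7-en-11-yl]oxy}-2H-chromen-2-one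
Product: 16 7-{[(3S,5S,6S,9R,10S)-3,6-dihydroxydrim-7-en-11-yl]oxy}-2H-chromen-2-one
Conditions: HF·pyridine, pyridine, THF, 0 °C → rt
Reagents that add atoms: none
Why: Fluoride-mediated desilylation under buffered, non-basic conditions frees the C6 alcohol without opening the coumarin lactone.

Step 12
Reactants: 16 7-{[(3S,5S,6S,9R,10S)-3,6-dihydroxydrim-7-en-11-yl]oxy}-2H-chromen-2-one
Product: 17 ferocaulidin, 7-{[(3S,5S,9R,10S)-3-hydroxy-6-oxodrim-7-en-11-yl]oxy}-2H-chromen-2-one
Conditions: activated MnO2 (excess), CH2Cl2, rt
Reagents that add atoms: none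
Why: MnO2 oxidation is selective for the allylic C6–OH over the saturated axial C3–OH and forms the C6 enone under neutral conditions, so neither the trans ring fusion at C5 nor the γ-position C9, whose deprotonation would expel the aryloxide, is disturbed.

Compound list
1 | 2,6-dimethyl-1,4-benzoquinone | CC1=CC(=O)C=C(C)C1=O | starting material
2 | 4-methylpenta-1,3-diene | CC(C)=CC=C | starting material
3 | (5S,10R)-11-nordrima-2,7-diene-6,9-dione, cis-fused [(4aS,8aR)-2,5,5,8a-tetramethyl-4a,5,8,8a-tetrahydronaphthalene-1,4-dione] | CC1=CC(=O)[C@H]2C(C)(C)C=CC[C@@]2(C)C1=O | intermediate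
4 | (5R,10R)-11-nordrima-2,7-diene-6,9-dione, trans-fused [(4aR,8aR)-2,5,5,8a-tetramethyl-4a,5,8,8a-tetrahydronaphthalene-1,4-dione] | CC1=CC(=O)[C@@H]2C(C)(C)C=CC[C@@]2(C)C1=O | intermediate
5 | (5R,6S,10R)-6-hydroxy-11-nordrima-2,7-dien-9-one | CC1=C[C@H](O)[C@@H]2C(C)(C)C=CC[C@@]2(C)C1=O | intermediate
6 | (5R,6S,10R)-6-(triethylsilyloxy)-11-nordrima-2,7-dien-9-one | CC1=C[C@H](O[Si](CC)(CC)CC)[C@@H]2C(C)(C)C=CC[C@@]2(C)C1=O | intermediate
7 | (2S,3R,5R,6S,10R)-2,3-epoxy-6-(triethylsilyloxy)-11-nordrim-7-en-9-one | CC1=C[C@H](O[Si](CC)(CC)CC)[C@@H]2C(C)(C)[C@H]3O[C@H]3C[C@@]2(C)C1=O | intermediate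
8 | (2S,3R,5R,6S,9R,10R)-2,3-epoxy-6-(triethylsilyloxy)-11-nordrim-7-en-9-ol | CC1=C[C@H](O[Si](CC)(CC)CC)[C@@H]2C(C)(C)[C@H]3O[C@H]3C[C@@]2(C)[C@@H]1O | intermediate (not isolated)
9 | (3S,5R,6S,9R,10R)-6-(triethylsilyloxy)-11-nordrim-7-ene-3,9-diol | CC1=C[C@H](O[Si](CC)(CC)CC)[C@@H]2C(C)(C)[C@@H](O)CC[C@@]2(C)[C@@H]1O | intermediate
10 | (3S,5R,6S,10R)-3-hydroxy-6-(triethylsilyloxy)-11-nordrim-7-en-9-one | CC1=C[C@H](O[Si](CC)(CC)CC)[C@@H]2C(C)(C)[C@@H](O)CC[C@@]2(C)C1=O | intermediate
11 | (3S,5S,6S,10R)-6-(triethylsilyloxy)drima-7,9(11)-dien-3-ol | CC1=C[C@H](O[Si](CC)(CC)CC)[C@@H]2C(C)(C)[C@@H](O)CC[C@@]2(C)C1=C | intermediate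
12 | (3S,5S,6S,9R,10S)-11-(9-borabicyclo[3.3.1]nonan-9-yl)-6-(triethylsilyloxy)drim-7-en-3-ol | CC1=C[C@H](O[Si](CC)(CC)CC)[C@@H]2C(C)(C)[C@@H](O)CC[C@@]2(C)[C@@H]1CB1C2CCCC1CCC2 | intermediate (not isolated)
13 | (3S,5S,6S,9R,10S)-6-(triethylsilyloxy)drim-7-ene-3,11-diol | CC1=C[C@H](O[Si](CC)(CC)CC)[C@@H]2C(C)(C)[C@@H](O)CC[C@@]2(C)[C@@H]1CO | intermediate
14 | umbelliferone (7-hydroxy-2H-chromen-2-one) | Oc1ccc2ccc(=O)oc2c1 | starting material
15 | 7-{[(3S,5S,6S,9R,10S)-3-hydroxy-6-(triethylsilyloxy)drim-7-en-11-yl]oxy}-2H-chromen-2-one | CC1=C[C@H](O[Si](CC)(CC)CC)[C@@H]2C(C)(C)[C@@H](O)CC[C@@]2(C)[C@@H]1COc1ccc2ccc(=O)oc2c1 | intermediate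
16 | 7-{[(3S,5S,6S,9R,10S)-3,6-dihydroxydrim-7-en-11-yl]oxy}-2H-chromen-2-one | CC1=C[C@H](O)[C@@H]2C(C)(C)[C@@H](O)CC[C@@]2(C)[C@@H]1COc1ccc2ccc(=O)oc2c1 | intermediate
17 | ferocaulidin, 7-{[(3S,5S,9R,10S)-3-hydroxy-6-oxodrim-7-en-11-yl]oxy}-2H-chromen-2-one | CC1=CC(=O)[C@@H]2C(C)(C)[C@@H](O)CC[C@@]2(C)[C@@H]1COc1ccc2ccc(=O)oc2c1 | target

Total steps: 12. Longest linear sequence: 12 steps (from 1 and 2 to 17); umbelliferone 14 enters in step 10.

Steps most likely to fail

Step 1 (carries the proposed method). The diene populates the s-cis conformer poorly, so cationic oligomerisation of 2 or an ene-type or open-chain Michael pathway may outrun ring closure. An unselective proton-catalysed background reaction may also erode the enantiomeric purity. The fallback uses known chemistry, sets out from 1 and returns at 3. Mesityl oxide is enolised at its acetyl methyl (LiN(i-Pr)2, THF, −78 °C) and silylated (TIPSOTf) to 4-methyl-2-(triisopropylsilyloxy)penta-1,3-diene F1. F1 belongs to the 2-silyloxydiene class for which the oxazaborolidinium-catalysed quinone cycloaddition is established, and its higher nucleophilicity should offset the Z-methyl. With 1 and the same catalyst its CH2 terminus should again bond to C10 and give the cis-fused silyl enol ether (5S,10R)-2-(triisopropylsilyloxy)-11-nordrima-2,7-diene-6,9-dione F2. CsF and PhNTf2 (DME, rt) should exchange silicon for the triflyl group without moving the double bond and give (5S,10R)-6,9-dioxo-11-nordrima-2,7-dien-2-yl trifluoromethanesulfonate F3. Formate hydrogenolysis (Pd(OAc)2, PPh3, Bu3N, HCO2H, DMF, 60 °C) then replaces the triflate by hydrogen and leaves the C2=C3 alkene of 3.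

Step 2. The equilibration at C5 may stop at a mixture if the cis-fused isomer is not much less stable than the trans one. The fallback runs from 3 to 4 under kinetic control. Soft enolisation of the only enolisable ketone (TBSOTf, Et3N, CH2Cl2, 0 °C) gives (10R)-6-(tert-butyldimethylsilyloxy)-11-nordrima-2,5,7-trien-9-one F4, in which C5 is planar. Protodesilylation at low temperature (HF·pyridine, THF, −78 °C) should deliver the proton to C5 on the face opposite the axial C10 methyl and give 4 whatever the equilibrium position. 4 is then reduced at once in step 3, after which C5 can no longer epimerise.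

Step 10. Displacement of the oxyphosphonium ion at the β-branched C11 may be slow, so that elimination toward the C9=C11 alkene or alkylation of the hydrazide takes over. The fallback runs from 13 to 15 and forms the other C–O bond. It is a C–O cross-coupling of the primary alcohol with commercial 7-bromocoumarin (Brc1ccc2ccc(=O)oc2c1) using [Pd(C3H5)Cl]2, the biarylphosphine RockPhos and Cs2CO3 in toluene at 90 °C. The oxygen of 13 is retained, no substitution at C11 is needed, and the hindered C3–OH should not compete. This fallback makes no new compound (F0).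

Further compounds
F1 | step 1 | 4-methyl-2-(triisopropylsilyloxy)penta-1,3-diene | CC(C)=CC(=C)O[Si](C(C)C)(C(C)C)C(C)C
F2 | step 1 | (5S,10R)-2-(triisopropylsilyloxy)-11-nordrima-2,7-diene-6,9-dione | CC1=CC(=O)[C@H]2C(C)(C)C=C(O[Si](C(C)C)(C(C)C)C(C)C)C[C@@]2(C)C1=O
F3 | step 1 | (5S,10R)-6,9-dioxo-11-nordrima-2,7-dien-2-yl trifluoromethanesulfonate | CC1=CC(=O)[C@H]2C(C)(C)C=C(OS(=O)(=O)C(F)(F)F)C[C@@]2(C)C1=O
F4 | step 2 | (10R)-6-(tert-butyldimethylsilyloxy)-11-nordrima-2,5,7-trien-9-one | CC1=CC(O[Si](C)(C)C(C)(C)C)=C2C(C)(C)C=CC[C@@]2(C)C1=O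
F0 | step 10 | none | none
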